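**Plan**

- Cuts: (i) the 5,5′-biaryl bond (Suzuki–Miyaura), giving fragment A (oxolane half, aryl bromide) and fragment B (tetralin half, aryl boronate); (ii) in B, the C1–C8a aryl–alkyl bond (Friedel–Crafts retron), leading back to an oxolane of the same type as A; (iii) in each oxolane, the C3–C4 bond, then the O1–C5 ether bond.
- Enabling feature: oxolane C3 carries CH2OH, so it can be the carbon radical released from a terminal epoxide. C4 carries an oxygen and a benzyl group, so it can be the siloxy-bearing carbon of an aryl-conjugated enol ether C4(OSiMe3)=CH–Ar. The O1–C5 ether is the tether that makes the union 5-exo.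
- Forward: aldehyde 1 → vinyl carbinol → Sharpless kinetic resolution to epoxy alcohol 4 (common to both halves) → O-alkylation with a 2-benzylallyl chloride → alkene cleavage → enol silylation → radical closure of the oxolane with Cp2TiCl (trivalent titanium).
- Fragment B: acid turns oxolane 27 into tetralin 28, which is borylated and joined to 16; hydrogenolysis of four benzyl ethers ends the route.
- Stereochemistry: the carbinol centre of 4 (kinetic resolution with D-(−)-diisopropyl tartrate) becomes C2 and is the only external source. C3 and C4 are set relative to it in the radical cyclization; tetralin C1 is set relative to C2 in the Friedel–Crafts closure.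

Key step: step 7

Assumption: benzyl ethers 1, 5 and 17 are taken as catalogue compounds (each is otherwise one O-benzylation of 5-bromovanillin, 5-bromo-2-methoxyphenol or 4-bromo-2-methoxyphenol); locants used below are oxolane O1, C2 (aryl), C3 (CH2OH), C4 (OH, benzyl), C5 and tetralin C1 (aryl), C2 (CH2OH), C3 (OH, CH2OH), C4, C6 (OMe), C7 (O).

**Route**

Step 1
Reactants: 1 4-(benzyloxy)-3-bromo-5-methoxybenzaldehyde; 2 vinylmagnesium bromide
Product: 3 (±)-1-[4-(benzyloxy)-3-bromo-5-methoxyphenyl]prop-2-en-1-ol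
Conditions: 2 (1.2 equiv), THF, −78 to 0 °C; aq. NH4Cl
Reagents that add atoms: none
Why: Grignard 1,2-addition to the aldehyde, the aryl bromide being inert to the vinyl Grignard reagent at this temperature; the carbinol centre forms as the racemate and is resolved in step 2.

Step 2
Reactants: 3 (±)-1-[4-(benzyloxy)-3-bromo-5-methoxyphenyl]prop-2-en-1-ol
Product: 4 (R)-[4-(benzyloxy)-3-bromo-5-methoxyphenyl][(2S)-oxiran-2-yl]methanol (anti epoxy alcohol)
Conditions: Ti(OiPr)4, D-(−)-diisopropyl tartrate, t-BuOOH (0.6 equiv), 4 Å molecular sieves, CH2Cl2, −20 °C, run to about half conversion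
Reagents that add atoms: tert-butyl hydroperoxide, CC(C)(C)OO
Why: Sharpless kinetic resolution, in which D-(−)-tartrate should epoxidize the (S)-1-arylallyl alcohol fast and anti, so 4 carries the carbinol configuration that becomes C2 of both halves (the slow enantiomer of 3 is separated; the epoxide centre is erased later at the radical stage).

Step 3
Reactants: 5 2-(benzyloxy)-4-bromo-1-methoxybenzene; 6 3-chloro-2-(chloromethyl)prop-1-ene
Product: 8 2-(benzyloxy)-4-[2-(chloromethyl)prop-2-en-1-yl]-1-methoxybenzene, via aryl Grignard reagent 7 (not isolated)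
Conditions: Mg, THF, 40 °C; added to 6 (3 equiv), CuI (5 mol%), THF, −20 to 0 °C
Reagents that add atoms: none
Why: Copper-catalysed allylic substitution of an aryl Grignard reagent on a symmetrical bis-allylic dichloride (SN2 and SN2′ give the same product), with excess dichloride and inverse addition to suppress double substitution; no stereocentre.

Step 4
Reactants: 4 (R)-[4-(benzyloxy)-3-bromo-5-methoxyphenyl][(2S)-oxiran-2-yl]methanol; 8 2-(benzyloxy)-4-[2-(chloromethyl)prop-2-en-1-yl]-1-methoxybenzene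
Product: 10 (2S)-2-[(R)-[4-(benzyloxy)-3-bromo-5-methoxyphenyl]({2-[3-(benzyloxy)-4-methoxybenzyl]prop-2-en-1-yl}oxy)methyl]oxirane, via sodium alkoxide 9 (not isolated)
Conditions: NaH (1.1 equiv), THF/DMF, 0 °C; 8 (1.2 equiv), Bu4NI (cat.), 0 °C to rt
Reagents that add atoms: none
Why: Williamson ether synthesis with a reactive allylic chloride under iodide catalysis at low temperature, where O-alkylation should outpace Payne rearrangement; both stereocentres of 4 are untouched.

Step 5
Reactants: 10 (2S)-2-[(R)-[4-(benzyloxy)-3-bromo-5-methoxyphenyl]({2-[3-(benzyloxy)-4-methoxybenzyl]prop-2-en-1-yl}oxy)methyl]oxirane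
Product: 12 1-[3-(benzyloxy)-4-methoxyphenyl]-3-{(R)-[4-(benzyloxy)-3-bromo-5-methoxyphenyl][(2S)-oxiran-2-yl]methoxy}propan-2-one, via vicinal diol 11 (not isolated)
Conditions: OsO4 (2 mol%), NaIO4 (4 equiv), 2,6-lutidine, dioxane/H2O, rt
Reagents that add atoms: osmium tetroxide, O=[Os](=O)(=O)=O (catalytic oxygen carrier); sodium periodate, [Na+].[O-]I(=O)(=O)=O (terminal oxidant)
Why: Lemieux–Johnson oxidation of the only alkene under buffered, near-neutral conditions that should spare the epoxide, the aryl bromide and the benzyl ethers; the diol centre is transient.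

Step 6
Reactants: 12 1-[3-(benzyloxy)-4-methoxyphenyl]-3-{(R)-[4-(benzyloxy)-3-bromo-5-methoxyphenyl][(2S)-oxiran-2-yl]methoxy}propan-2-one
Product: 14 {[(Z)-1-[3-(benzyloxy)-4-methoxyphenyl]-3-{(R)-[4-(benzyloxy)-3-bromo-5-methoxyphenyl][(2S)-oxiran-2-yl]methoxy}prop-1-en-2-yl]oxy}trimethylsilane, via lithium enolate 13 (not isolated)
Conditions: Me3SiCl (1.5 equiv), then LiN(SiMe3)2 (1.1 equiv), THF, −78 °C (in-situ quench); pentane, filtration, used at once
Reagents that add atoms: chlorotrimethylsilane, C[Si](C)(C)Cl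
Why: Kinetic enolization with in-situ silylation, in which the more acidic benzylic protons are removed and the α-alkoxy side is kinetically disfavoured, so the aryl-conjugated silyl enol ether should form while the epoxide is inert to the amide base at −78 °C; alkene geometry is not critical.

Step 7
Reactants: 14 {[(Z)-1-[3-(benzyloxy)-4-methoxyphenyl]-3-{(R)-[4-(benzyloxy)-3-bromo-5-methoxyphenyl][(2S)-oxiran-2-yl]methoxy}prop-1-en-2-yl]oxy}trimethylsilane
Product: 16 (2S,3R,4S)-2-[4-(benzyloxy)-3-bromo-5-methoxyphenyl]-4-[3-(benzyloxy)-4-methoxybenzyl]-3-(hydroxymethyl)oxolan-4-ol, via trimethylsilyl ether 15 (not isolated)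
Conditions: Cp2TiCl2 (2.2 equiv), Zn dust, THF, rt (gives Cp2TiCl); added slowly to 14 and 1,4-cyclohexadiene (5 equiv) in THF (0.02 M), rt; aq. NaHCO3; then K2CO3 (cat.), MeOH, rt
Reagents that add atoms: none
Why: Proposed new method: Cp2TiCl (trivalent titanium) opens the terminal epoxide by electron transfer to give the secondary C3 radical bearing CH2O–Ti, which should add 5-exo-trig to the siloxy-bearing carbon of the aryl-conjugated enol ether (forming C3–C4 and the oxolane) to leave a benzylic radical that 1,4-cyclohexadiene reduces by hydrogen-atom transfer, after which methanolysis frees the tertiary alcohol. The closest known reaction type is the Nugent–RajanBabu epoxide radical cyclization of 1-aryl-2,3-epoxypropyl cinnamyl ethers to 2-aryl-4-benzyl-3-(hydroxymethyl)oxolanes; attack at an oxygen-bearing alkene carbon is the new element, argued from the larger LUMO coefficient at that carbon of an enol ether toward a nucleophilic alkyl radical and from the benzylic stabilization that only the 5-exo mode gains. Both epoxide epimers give the same planar radical, so C3 is set in the chair-like transition state in which the C2 aryl group lies pseudoequatorial and CH2OTi turns away from it (2,3-trans). C4 is set in the same transition state: the exocyclic CH–Ar carbon takes the pseudoequatorial site cis to CH2OTi, as in the known cinnamyl-ether cyclizations, which leaves the siloxy oxygen trans to CH2OH; this is why the acceptor is held at the enol-ether and not the ketone oxidation level, where oxygen would be the exocyclic atom. The step needs cyclization to outrun reduction of the C3 radical by a second Cp2TiCl (deoxygenation to the allyl ether) and 5-exo to beat 6-endo closure, which slow addition of the reagent at high dilution and the styrene-type acceptor are meant to secure.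

Step 8
Reactants: 17 1-(benzyloxy)-4-bromo-2-methoxybenzene; 6 3-chloro-2-(chloromethyl)prop-1-ene
Product: 19 1-(benzyloxy)-4-[2-(chloromethyl)prop-2-en-1-yl]-2-methoxybenzene, via aryl Grignard reagent 18 (not isolated)
Conditions: Mg, THF, 40 °C; added to 6 (3 equiv), CuI (5 mol%), THF, −20 to 0 °C
Reagents that add atoms: none
Why: Same copper-catalysed allylic substitution as step 3, with the regioisomeric aryl Grignard reagent; no stereocentre.

Step 9
Reactants: 4 (R)-[4-(benzyloxy)-3-bromo-5-methoxyphenyl][(2S)-oxiran-2-yl]methanol; 19 1-(benzyloxy)-4-[2-(chloromethyl)prop-2-en-1-yl]-2-methoxybenzene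
Product: 21 (2S)-2-[(R)-[4-(benzyloxy)-3-bromo-5-methoxyphenyl]({2-[4-(benzyloxy)-3-methoxybenzyl]prop-2-en-1-yl}oxy)methyl]oxirane, via potassium alkoxide 20 (not isolated)
Conditions: KN(SiMe3)2 (1.05 equiv), THF, −78 °C; 19 (1.2 equiv), Bu4NI (cat.), −78 to 0 °C
Reagents that add atoms: none
Why: Williamson ether synthesis through the potassium alkoxide, which a soluble amide base forms cleanly at low temperature and which the reactive allylic chloride should trap under iodide catalysis before Payne rearrangement can intervene; the stereocentres of 4 are untouched.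

Step 10
Reactants: 21 (2S)-2-[(R)-[4-(benzyloxy)-3-bromo-5-methoxyphenyl]({2-[4-(benzyloxy)-3-methoxybenzyl]prop-2-en-1-yl}oxy)methyl]oxirane
Product: 23 1-[4-(benzyloxy)-3-methoxyphenyl]-3-{(R)-[4-(benzyloxy)-3-bromo-5-methoxyphenyl][(2S)-oxiran-2-yl]methoxy}propan-2-one, via vicinal diol 22 (not isolated)
Conditions: OsO4 (2 mol%), NaIO4 (4 equiv), 2,6-lutidine, dioxane/H2O, rt
Reagents that add atoms: osmium tetroxide, O=[Os](=O)(=O)=O (catalytic oxygen carrier); sodium periodate, [Na+].[O-]I(=O)(=O)=O (terminal oxidant)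
Why: Lemieux–Johnson oxidation as in step 5.

Step 11
Reactants: 23 1-[4-(benzyloxy)-3-methoxyphenyl]-3-{(R)-[4-(benzyloxy)-3-bromo-5-methoxyphenyl][(2S)-oxiran-2-yl]methoxy}propan-2-one
Product: 25 {[(Z)-1-[4-(benzyloxy)-3-methoxyphenyl]-3-{(R)-[4-(benzyloxy)-3-bromo-5-methoxyphenyl][(2S)-oxiran-2-yl]methoxy}prop-1-en-2-yl]oxy}trimethylsilane, via lithium enolate 24 (not isolated)
Conditions: Me3SiCl (1.5 equiv), then LiN(SiMe3)2 (1.1 equiv), THF, −78 °C; pentane, filtration, used at once
Reagents that add atoms: chlorotrimethylsilane, C[Si](C)(C)Cl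
Why: Kinetic benzylic enolization with in-situ silylation as in step 6.

Step 12
Reactants: 25 {[(Z)-1-[4-(benzyloxy)-3-methoxyphenyl]-3-{(R)-[4-(benzyloxy)-3-bromo-5-methoxyphenyl][(2S)-oxiran-2-yl]methoxy}prop-1-en-2-yl]oxy}trimethylsilane
Product: 27 (2S,3R,4S)-2-[4-(benzyloxy)-3-bromo-5-methoxyphenyl]-4-[4-(benzyloxy)-3-methoxybenzyl]-3-(hydroxymethyl)oxolan-4-ol, via trimethylsilyl ether 26 (not isolated)
Conditions: Cp2TiCl2 (2.2 equiv), Zn dust, THF, rt; added slowly to 25 and 1,4-cyclohexadiene (5 equiv) in THF (0.02 M), rt; aq. NaHCO3; then K2CO3 (cat.), MeOH, rt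
Reagents that add atoms: none
Why: Proposed new method: as in step 7, the epoxide-derived C3 radical (Cp2TiCl, trivalent titanium) should add 5-exo-trig to the siloxy-bearing carbon of the styrenyl enol ether through the same chair-like transition state (C2 aryl pseudoequatorial gives 2,3-trans; exocyclic CH–Ar carbon cis to CH2OTi puts the C4 oxygen trans to CH2OH), the closest known reaction type being the Nugent–RajanBabu cyclization of epoxy cinnamyl ethers to 4-benzyl-3-(hydroxymethyl)oxolanes.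

Step 13
Reactants: 27 (2S,3R,4S)-2-[4-(benzyloxy)-3-bromo-5-methoxyphenyl]-4-[4-(benzyloxy)-3-methoxybenzyl]-3-(hydroxymethyl)oxolan-4-ol
Product: 28 (1S,2S,3S)-7-(benzyloxy)-1-[4-(benzyloxy)-3-bromo-5-methoxyphenyl]-2,3-bis(hydroxymethyl)-6-methoxy-1,2,3,4-tetrahydronaphthalen-3-ol
Conditions: CF3CO2H (3 equiv), CH2Cl2, 0 °C; NaHCO3, MeOH work-up
Reagents that add atoms: none
Why: Intramolecular Friedel–Crafts alkylation (the olivil-to-cycloolivil type of rearrangement), in which acid ionizes the benzylic C2–O1 bond and the cation is captured by the benzyl ring para to its methoxy group in a six-membered closure; the aryl group should take the pseudoequatorial position trans to the adjacent CH2OH, the two other centres are not touched, and the former C5 becomes the second CH2OH.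

Step 14
Reactants: 28 (1S,2S,3S)-7-(benzyloxy)-1-[4-(benzyloxy)-3-bromo-5-methoxyphenyl]-2,3-bis(hydroxymethyl)-6-methoxy-1,2,3,4-tetrahydronaphthalen-3-ol
Product: 29 (1S,2S,3S)-7-(benzyloxy)-1-[4-(benzyloxy)-3-methoxy-5-(4,4,5,5-tetramethyl-1,3,2-dioxaborolan-2-yl)phenyl]-2,3-bis(hydroxymethyl)-6-methoxy-1,2,3,4-tetrahydronaphthalen-3-ol
Conditions: bis(pinacolato)diboron (1.5 equiv), Pd(dppf)Cl2 (5 mol%), KOAc (3 equiv), dioxane, 90 °C
Reagents that add atoms: bis(pinacolato)diboron, CC1(C)OB(OC1(C)C)B1OC(C)(C)C(C)(C)O1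
Why: Miyaura borylation of the aryl bromide, which tolerates free hydroxyl groups and leaves all stereocentres alone.

Step 15
Reactants: 16 (2S,3R,4S)-2-[4-(benzyloxy)-3-bromo-5-methoxyphenyl]-4-[3-(benzyloxy)-4-methoxybenzyl]-3-(hydroxymethyl)oxolan-4-ol; 29 the aryl boronate of fragment B
Product: 30 tetra-O-benzyl ether of the target (16 and 28 joined at their former C–Br carbons)
Conditions: Pd(OAc)2 (5 mol%), SPhos (10 mol%), K3PO4 (3 equiv), toluene/H2O, 80 °C
Reagents that add atoms: none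
Why: Suzuki–Miyaura coupling with a biaryl dialkylphosphine ligand suited to two ortho-alkoxy partners; the new biaryl axis has only two ortho substituents and is not a stereogenic element.

Step 16
Reactants: 30 tetra-O-benzyl ether of the target
Product: 31 CNP0252244.1
Conditions: H2 (1 atm), 10% Pd/C, EtOAc/MeOH, rt, stopped at four equivalents of uptake
Reagents that add atoms: none
Why: Hydrogenolysis of the four aryl benzyl ethers, which under neutral conditions should be much faster than cleavage of the cyclic benzylic ether or of the benzylic C–C bonds; no stereocentre is affected.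

**Compound list**

1 | 4-(benzyloxy)-3-bromo-5-methoxybenzaldehyde | O=Cc1cc(OC)c(OCc2ccccc2)c(Br)c1 | starting material
2 | vinylmagnesium bromide | C=C[Mg]Br | starting material
3 | (±)-1-[4-(benzyloxy)-3-bromo-5-methoxyphenyl]prop-2-en-1-ol (racemic) | C=CC(O)c1cc(OC)c(OCc2ccccc2)c(Br)c1 | intermediate
4 | (R)-[4-(benzyloxy)-3-bromo-5-methoxyphenyl][(2S)-oxiran-2-yl]methanol | O[C@H](c1cc(OC)c(OCc2ccccc2)c(Br)c1)[C@@H]1CO1 | intermediate
5 | 2-(benzyloxy)-4-bromo-1-methoxybenzene | COc1ccc(Br)cc1OCc1ccccc1 | starting material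
6 | 3-chloro-2-(chloromethyl)prop-1-ene | C=C(CCl)CCl | starting material
7 | [3-(benzyloxy)-4-methoxyphenyl]magnesium bromide | COc1ccc([Mg]Br)cc1OCc1ccccc1 | intermediate
8 | 2-(benzyloxy)-4-[2-(chloromethyl)prop-2-en-1-yl]-1-methoxybenzene | C=C(CCl)Cc1ccc(OC)c(OCc2ccccc2)c1 | intermediate
9 | sodium alkoxide of 4 | [Na+].[O-][C@H](c1cc(OC)c(OCc2ccccc2)c(Br)c1)[C@@H]1CO1 | intermediate
10 | (2S)-2-[(R)-[4-(benzyloxy)-3-bromo-5-methoxyphenyl]({2-[3-(benzyloxy)-4-methoxybenzyl]prop-2-en-1-yl}oxy)methyl]oxirane | C=C(Cc1ccc(OC)c(OCc2ccccc2)c1)CO[C@H](c1cc(OC)c(OCc2ccccc2)c(Br)c1)[C@@H]1CO1 | intermediate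
11 | 2-[3-(benzyloxy)-4-methoxybenzyl]-3-{(R)-[4-(benzyloxy)-3-bromo-5-methoxyphenyl][(2S)-oxiran-2-yl]methoxy}propane-1,2-diol (both epimers at the diol carbon) | OCC(O)(Cc1ccc(OC)c(OCc2ccccc2)c1)CO[C@H](c1cc(OC)c(OCc2ccccc2)c(Br)c1)[C@@H]1CO1 | intermediate
12 | 1-[3-(benzyloxy)-4-methoxyphenyl]-3-{(R)-[4-(benzyloxy)-3-bromo-5-methoxyphenyl][(2S)-oxiran-2-yl]methoxy}propan-2-one | O=C(Cc1ccc(OC)c(OCc2ccccc2)c1)CO[C@H](c1cc(OC)c(OCc2ccccc2)c(Br)c1)[C@@H]1CO1 | intermediate
13 | lithium (Z)-enolate of 12 on the benzylic side | [Li+].[O-]/C(=C\c1ccc(OC)c(OCc2ccccc2)c1)CO[C@H](c1cc(OC)c(OCc2ccccc2)c(Br)c1)[C@@H]1CO1 | intermediate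
14 | (Z)-trimethylsilyl enol ether of 12 (aryl-conjugated) | C[Si](C)(C)O/C(=C\c1ccc(OC)c(OCc2ccccc2)c1)CO[C@H](c1cc(OC)c(OCc2ccccc2)c(Br)c1)[C@@H]1CO1 | intermediate
15 | 4-O-trimethylsilyl ether of 16 | COc1ccc(C[C@@]2(O[Si](C)(C)C)CO[C@H](c3cc(OC)c(OCc4ccccc4)c(Br)c3)[C@H]2CO)cc1OCc1ccccc1 | intermediate
16 | (2S,3R,4S)-2-[4-(benzyloxy)-3-bromo-5-methoxyphenyl]-4-[3-(benzyloxy)-4-methoxybenzyl]-3-(hydroxymethyl)oxolan-4-ol (fragment A) | COc1ccc(C[C@@]2(O)CO[C@H](c3cc(OC)c(OCc4ccccc4)c(Br)c3)[C@H]2CO)cc1OCc1ccccc1 | intermediate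
17 | 1-(benzyloxy)-4-bromo-2-methoxybenzene | COc1cc(Br)ccc1OCc1ccccc1 | starting material
18 | [4-(benzyloxy)-3-methoxyphenyl]magnesium bromide | COc1cc([Mg]Br)ccc1OCc1ccccc1 | intermediate
19 | 1-(benzyloxy)-4-[2-(chloromethyl)prop-2-en-1-yl]-2-methoxybenzene | C=C(CCl)Cc1ccc(OCc2ccccc2)c(OC)c1 | intermediate
20 | potassium alkoxide of 4 | [K+].[O-][C@H](c1cc(OC)c(OCc2ccccc2)c(Br)c1)[C@@H]1CO1 | intermediate
21 | (2S)-2-[(R)-[4-(benzyloxy)-3-bromo-5-methoxyphenyl]({2-[4-(benzyloxy)-3-methoxybenzyl]prop-2-en-1-yl}oxy)methyl]oxirane | C=C(Cc1ccc(OCc2ccccc2)c(OC)c1)CO[C@H](c1cc(OC)c(OCc2ccccc2)c(Br)c1)[C@@H]1CO1 | intermediate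
22 | 2-[4-(benzyloxy)-3-methoxybenzyl]-3-{(R)-[4-(benzyloxy)-3-bromo-5-methoxyphenyl][(2S)-oxiran-2-yl]methoxy}propane-1,2-diol (both epimers at the diol carbon) | OCC(O)(Cc1ccc(OCc2ccccc2)c(OC)c1)CO[C@H](c1cc(OC)c(OCc2ccccc2)c(Br)c1)[C@@H]1CO1 | intermediate
23 | 1-[4-(benzyloxy)-3-methoxyphenyl]-3-{(R)-[4-(benzyloxy)-3-bromo-5-methoxyphenyl][(2S)-oxiran-2-yl]methoxy}propan-2-one | O=C(Cc1ccc(OCc2ccccc2)c(OC)c1)CO[C@H](c1cc(OC)c(OCc2ccccc2)c(Br)c1)[C@@H]1CO1 | intermediate
24 | lithium (Z)-enolate of 23 on the benzylic side | [Li+].[O-]/C(=C\c1ccc(OCc2ccccc2)c(OC)c1)CO[C@H](c1cc(OC)c(OCc2ccccc2)c(Br)c1)[C@@H]1CO1 | intermediate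
25 | (Z)-trimethylsilyl enol ether of 23 (aryl-conjugated) | C[Si](C)(C)O/C(=C\c1ccc(OCc2ccccc2)c(OC)c1)CO[C@H](c1cc(OC)c(OCc2ccccc2)c(Br)c1)[C@@H]1CO1 | intermediate
26 | 4-O-trimethylsilyl ether of 27 | COc1cc(C[C@@]2(O[Si](C)(C)C)CO[C@H](c3cc(OC)c(OCc4ccccc4)c(Br)c3)[C@H]2CO)ccc1OCc1ccccc1 | intermediate
27 | (2S,3R,4S)-2-[4-(benzyloxy)-3-bromo-5-methoxyphenyl]-4-[4-(benzyloxy)-3-methoxybenzyl]-3-(hydroxymethyl)oxolan-4-ol | COc1cc(C[C@@]2(O)CO[C@H](c3cc(OC)c(OCc4ccccc4)c(Br)c3)[C@H]2CO)ccc1OCc1ccccc1 | intermediate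
28 | (1S,2S,3S)-7-(benzyloxy)-1-[4-(benzyloxy)-3-bromo-5-methoxyphenyl]-2,3-bis(hydroxymethyl)-6-methoxy-1,2,3,4-tetrahydronaphthalen-3-ol | COc1cc(cc(Br)c1OCc1ccccc1)[C@H]1c2cc(OCc3ccccc3)c(OC)cc2C[C@@](O)(CO)[C@@H]1CO | intermediate
29 | pinacol boronate of 28 (Bpin in place of Br; fragment B) | COc1cc(cc(B2OC(C)(C)C(C)(C)O2)c1OCc1ccccc1)[C@H]1c2cc(OCc3ccccc3)c(OC)cc2C[C@@](O)(CO)[C@@H]1CO | intermediate
30 | tetra-O-benzyl ether of the target (5,5′-biaryl of 16 and 28) | COc1ccc(C[C@@]2(O)CO[C@H](c3cc(OC)c(OCc4ccccc4)c(-c5cc([C@H]6c7cc(OCc8ccccc8)c(OC)cc7C[C@@](O)(CO)[C@@H]6CO)cc(OC)c5OCc9ccccc9)c3)[C@H]2CO)cc1OCc1ccccc1 | intermediate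
31 | CNP0252244.1: (2S,3R,4S)-4-(3-hydroxy-4-methoxybenzyl)-3-(hydroxymethyl)-2-aryl-oxolan-4-ol whose 4-hydroxy-3-methoxyphenyl group is joined at C5 to C5′ of the 4-hydroxy-3-methoxyphenyl group on C1 of (1S,2S,3S)-2,3-bis(hydroxymethyl)-6-methoxy-1,2,3,4-tetrahydronaphthalene-3,7-diol | COc1ccc(C[C@@]2(O)CO[C@H](c3cc(OC)c(O)c(-c4cc([C@H]5c6cc(O)c(OC)cc6C[C@@](O)(CO)[C@@H]5CO)cc(OC)c4O)c3)[C@H]2CO)cc1O | target

**Count and risks**

Total steps: 16. Longest linear sequence: 10 (steps 1, 2, 9, 10, 11, 12, 13, 14, 15, 16).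

Most likely to fail:

1. Step 7 (labelled). The C3 radical may be reduced and deoxygenated before it adds to the hindered, oxygen-bearing alkene carbon; it may close 6-endo; the benzylic radical may be reduced further and lose the β-siloxy group; or the face selectivity at C4 may be poor. The fallback uses known chemistry and sets out from 5 and 4. Sonogashira coupling of 5 with propargyl alcohol (Pd(PPh3)2Cl2, CuI, Et3N, 70 °C) would give 3-[3-(benzyloxy)-4-methoxyphenyl]prop-2-yn-1-ol F1. Appel bromination (CBr4, PPh3) would give 2-(benzyloxy)-4-(3-bromoprop-1-yn-1-yl)-1-methoxybenzene F2, and alkylation of sodium alkoxide 9 with it would give the epoxy aryl-propargyl ether F3. The established Cp2TiCl 5-exo-dig cyclization of such ethers would give the 2,3-trans 4-benzylidene oxolane F4 (alkene geometry immaterial). Dimethyldioxirane should epoxidize the exocyclic alkene on the face anti to the C3 hydroxymethyl group to give spiro-epoxide F5. Cp2TiCl with 1,4-cyclohexadiene then opens F5 to the benzylic radical and reduces it, so the oxygen stays on C4 trans to CH2OH; the route is rejoined at 16.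

2. Step 12 (labelled). The same processes as in step 7 may intervene. The fallback uses the same known sequence and sets out from 17 and 4. Sonogashira coupling of 17 with propargyl alcohol would give 3-[4-(benzyloxy)-3-methoxyphenyl]prop-2-yn-1-ol F6, Appel bromination the propargylic bromide F7, and alkylation of potassium alkoxide 20 the epoxy aryl-propargyl ether F8. Cp2TiCl 5-exo-dig cyclization would give the 4-benzylidene oxolane F9, dimethyldioxirane the spiro-epoxide F10, and reductive opening with Cp2TiCl and 1,4-cyclohexadiene rejoins the route at 27.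

3. Step 2. The Lewis-acidic titanium tartrate may ionize the electron-rich benzylic alcohol (racemization, allylic transposition) or open the aryl-substituted epoxy alcohol, eroding yield and enantiopurity. The fallback sets out from 3. Lipase-mediated acylation (Candida antarctica lipase B, vinyl acetate, t-BuOMe, rt) should, by the usual empirical preference of this enzyme for the (R)-carbinol, leave (S)-1-[4-(benzyloxy)-3-bromo-5-methoxyphenyl]prop-2-en-1-ol F11 and convert the other enantiomer into its (R)-acetate F12, which is separated. Hydroxyl-directed epoxidation of F11 (VO(acac)2, t-BuOOH, CH2Cl2) would give 4 together with its epoxide epimer F13. Both are carried on, since they give the same C3 radical; the route is rejoined at 4.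

**Further compounds**

F1 | step 7 | 3-[3-(benzyloxy)-4-methoxyphenyl]prop-2-yn-1-ol | OCC#Cc1ccc(OC)c(OCc2ccccc2)c1
F2 | step 7 | 2-(benzyloxy)-4-(3-bromoprop-1-yn-1-yl)-1-methoxybenzene | BrCC#Cc1ccc(OC)c(OCc2ccccc2)c1
F3 | step 7 | (2S)-2-[(R)-[4-(benzyloxy)-3-bromo-5-methoxyphenyl]({3-[3-(benzyloxy)-4-methoxyphenyl]prop-2-yn-1-yl}oxy)methyl]oxirane | COc1ccc(C#CCO[C@H](c2cc(OC)c(OCc3ccccc3)c(Br)c2)[C@@H]2CO2)cc1OCc1ccccc1
F4 | step 7 | [(2S,3R)-2-[4-(benzyloxy)-3-bromo-5-methoxyphenyl]-4-[3-(benzyloxy)-4-methoxybenzylidene]oxolan-3-yl]methanol (E/Z not controlled) | COc1ccc(C=C2CO[C@H](c3cc(OC)c(OCc4ccccc4)c(Br)c3)[C@H]2CO)cc1OCc1ccccc1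
F5 | step 7 | spiro-epoxide of F4 at the exocyclic alkene, epoxide oxygen on C4 anti to the C3 hydroxymethyl group (benzylic epoxide centre not controlled) | COc1ccc(C3[C@@]4(O3)CO[C@H](c5cc(OC)c(OCc6ccccc6)c(Br)c5)[C@H]4CO)cc1OCc1ccccc1
F6 | step 12 | 3-[4-(benzyloxy)-3-methoxyphenyl]prop-2-yn-1-ol | OCC#Cc1ccc(OCc2ccccc2)c(OC)c1
F7 | step 12 | 1-(benzyloxy)-4-(3-bromoprop-1-yn-1-yl)-2-methoxybenzene | BrCC#Cc1ccc(OCc2ccccc2)c(OC)c1
F8 | step 12 | (2S)-2-[(R)-[4-(benzyloxy)-3-bromo-5-methoxyphenyl]({3-[4-(benzyloxy)-3-methoxyphenyl]prop-2-yn-1-yl}oxy)methyl]oxirane | COc1cc(C#CCO[C@H](c2cc(OC)c(OCc3ccccc3)c(Br)c2)[C@@H]2CO2)ccc1OCc1ccccc1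
F9 | step 12 | [(2S,3R)-2-[4-(benzyloxy)-3-bromo-5-methoxyphenyl]-4-[4-(benzyloxy)-3-methoxybenzylidene]oxolan-3-yl]methanol (E/Z not controlled) | COc1cc(C=C2CO[C@H](c3cc(OC)c(OCc4ccccc4)c(Br)c3)[C@H]2CO)ccc1OCc1ccccc1
F10 | step 12 | spiro-epoxide of F9 at the exocyclic alkene, epoxide oxygen on C4 anti to the C3 hydroxymethyl group (benzylic epoxide centre not controlled) | COc1cc(C3[C@@]4(O3)CO[C@H](c5cc(OC)c(OCc6ccccc6)c(Br)c5)[C@H]4CO)ccc1OCc1ccccc1
F11 | step 2 | (S)-1-[4-(benzyloxy)-3-bromo-5-methoxyphenyl]prop-2-en-1-ol | O[C@H](c1cc(OC)c(OCc2ccccc2)c(Br)c1)C=C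
F12 | step 2 | (R)-1-[4-(benzyloxy)-3-bromo-5-methoxyphenyl]prop-2-en-1-yl acetate | CC(=O)O[C@@H](c1cc(OC)c(OCc2ccccc2)c(Br)c1)C=C
F13 | step 2 | (R)-[4-(benzyloxy)-3-bromo-5-methoxyphenyl][(2R)-oxiran-2-yl]methanol (epoxide epimer of 4) | O[C@H](c1cc(OC)c(OCc2ccccc2)c(Br)c1)[C@H]1CO1
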